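**Retrosynthetic overview**
- The target comes from its bis-TBS ether by buffered fluoride desilylation.
- The C3–C7′ bond comes from a trans- and syn-selective aldol of the zirconium enolate of an (R)-β-benzyl-γ-butyrolactone with O-TBS-vanillin; this sets C3 and C7′.
- Key step: the C4–C5 bond comes from an NHC-catalysed homoenolate (d3) annulation of a 4-arylbut-2-enal with formaldehyde. The enal β-carbon and the formaldehyde carbon are both electrophilic by nature. This step closes the only ring (the lactone) and sets C4.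
- The enal comes from O-TBS-eugenol and crotonaldehyde by cross-metathesis; eugenol and vanillin supply the two aryl units.

Assumption: the (5aS,10bR) triazolium catalyst is taken to give the R lactone (if the sense proves opposite, its commercial enantiomer is used), and formaldehyde is charged as paraformaldehyde.

**Step 1**
Reactants: 1 eugenol (4-allyl-2-methoxyphenol)
Product: 2 (4-allyl-2-methoxyphenoxy)(tert-butyl)dimethylsilane
Conditions: TBSCl, imidazole, CH2Cl2, rt
Reagents that add atoms: tert-butyldimethylsilyl chloride, CC(C)(C)[Si](C)(C)Cl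
Why: Imidazole-promoted O-silylation of a phenol (silyl ether formation), needed because a free phenol would quench the acyl azolium and the enolate later on; no stereocenter is formed.

**Step 2**
Reactants: 2 (4-allyl-2-methoxyphenoxy)(tert-butyl)dimethylsilane; 3 (E)-but-2-enal (crotonaldehyde)
Product: 4 (E)-4-[4-(tert-butyldimethylsilyloxy)-3-methoxyphenyl]but-2-enal
Conditions: Hoveyda–Grubbs II (2.5 mol %), crotonaldehyde (5 equiv), 1,4-benzoquinone (10 mol %), CH2Cl2, 40 °C
Reagents that add atoms: none
Why: Olefin cross-metathesis of a terminal allylarene with an electron-poor enal is selective for the E cross product and is driven by loss of propene, while benzoquinone suppresses Ru–H migration of the allyl double bond.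

**Step 3**
Reactants: 4 (E)-4-[4-(tert-butyldimethylsilyloxy)-3-methoxyphenyl]but-2-enal; 5 formaldehyde (charged as paraformaldehyde)
Product: 8 (R)-4-[4-(tert-butyldimethylsilyloxy)-3-methoxybenzyl]dihydrofuran-2(3H)-one, via Breslow homoenolate 6 (not isolated), via acyl azolium alkoxide 7 (not isolated)
Conditions: (CH2O)n (5 equiv), (5aS,10bR)-N-mesityl aminoindanol-derived triazolium chloride (10 mol %), iPr2NEt (20 mol %), THF, 40 °C, slow addition of 4
Reagents that add atoms: none
Why: Proposed new method: the carbene adds to the aldehyde of 4 to give the extended Breslow intermediate 6, whose β-carbon (now a d3 nucleophile) attacks formaldehyde on the face left open by the aminoindanol backbone, setting C4 as R; tautomerisation gives acyl azolium 7, whose alkoxide closes the lactone and releases the catalyst. The closest known reactions are the NHC-catalysed enal + aldehyde γ-butyrolactone annulation and the NHC-catalysed hydroxymethylation of aldehydes with paraformaldehyde, and the N-mesityl triazolium is chosen because it favours homoenolate over acyl-anion reactivity of enals.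

**Step 4**
Reactants: 9 vanillin (4-hydroxy-3-methoxybenzaldehyde)
Product: 10 4-(tert-butyldimethylsilyloxy)-3-methoxybenzaldehyde
Conditions: TBSCl, imidazole, CH2Cl2, rt
Reagents that add atoms: tert-butyldimethylsilyl chloride, CC(C)(C)[Si](C)(C)Cl
Why: Phenol silylation (silyl ether formation) removes the acidic OH and restores full electrophilicity to the aldehyde for the aldol step; no stereocenter is formed.

**Step 5**
Reactants: 8 (R)-4-[4-(tert-butyldimethylsilyloxy)-3-methoxybenzyl]dihydrofuran-2(3H)-one; 10 4-(tert-butyldimethylsilyloxy)-3-methoxybenzaldehyde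
Product: 13 (3S,4R)-3-[(S)-[4-(tert-butyldimethylsilyloxy)-3-methoxyphenyl](hydroxy)methyl]-4-[4-(tert-butyldimethylsilyloxy)-3-methoxybenzyl]dihydrofuran-2(3H)-one, via lithium enolate 11 (not isolated), via zirconium enolate 12 (not isolated)
Conditions: LDA (1.1 equiv), THF, −78 °C; Cp2ZrCl2 (1.2 equiv), −78 °C, 30 min; 10 (1.2 equiv), −78 °C; aq NH4Cl at −78 °C
Reagents that add atoms: none
Why: Aldol addition of a zirconium enolate: the aldehyde adds anti to the C4 benzyl group (3,4-trans, C3 = S), and chlorozirconocene enolates give syn (erythro) aldols irrespective of enolate geometry, which with this trans lactone corresponds to C7′ = S; the cold quench prevents retro-aldol equilibration.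

**Step 6**
Reactants: 13 (3S,4R)-3-[(S)-[4-(tert-butyldimethylsilyloxy)-3-methoxyphenyl](hydroxy)methyl]-4-[4-(tert-butyldimethylsilyloxy)-3-methoxybenzyl]dihydrofuran-2(3H)-one
Product: 14 (3S,4R)-3-[(S)-hydroxy(4-hydroxy-3-methoxyphenyl)methyl]-4-(4-hydroxy-3-methoxybenzyl)dihydrofuran-2(3H)-one
Conditions: TBAF (2.4 equiv), AcOH (2.6 equiv), THF, 0 °C
Reagents that add atoms: none
Why: Fluoride-mediated cleavage of aryl silyl ethers is fast, and the acetic acid buffer keeps the phenols protonated, so neither retro-aldol nor quinone-methide epimerisation at C7′ is triggered; no stereocenter is touched.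

**Compound list**
1 | eugenol (4-allyl-2-methoxyphenol) | C=CCc1ccc(O)c(OC)c1 | starting material
2 | (4-allyl-2-methoxyphenoxy)(tert-butyl)dimethylsilane | C=CCc1ccc(O[Si](C)(C)C(C)(C)C)c(OC)c1 | intermediate
3 | (E)-but-2-enal (crotonaldehyde) | C/C=C/C=O | starting material
4 | (E)-4-[4-(tert-butyldimethylsilyloxy)-3-methoxyphenyl]but-2-enal | O=C/C=C/Cc1ccc(O[Si](C)(C)C(C)(C)C)c(OC)c1 | intermediate
5 | formaldehyde (charged as paraformaldehyde) | C=O | starting material
6 | Breslow homoenolate: (E)-dienol formed from 4 and the (5aS,10bR) N-mesityl triazolylidene, nucleophilic at C3 of the enal | COc1cc(C/C=C/C(O)=C2N(c3c(C)cc(C)cc3C)N=C3CO[C@H]4Cc5ccccc5[C@H]4N23)ccc1O[Si](C)(C)C(C)(C)C | intermediate (not isolated)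
7 | acyl azolium alkoxide: (R)-3-(arylmethyl)-4-oxidobutanoyl triazolium zwitterion | COc1cc(C[C@@H](C[O-])CC(=O)c2n3c(n[n+]2-c2c(C)cc(C)cc2C)CO[C@H]2Cc4ccccc4[C@H]23)ccc1O[Si](C)(C)C(C)(C)C | intermediate (not isolated)
8 | (R)-4-[4-(tert-butyldimethylsilyloxy)-3-methoxybenzyl]dihydrofuran-2(3H)-one | COc1cc(C[C@H]2COC(=O)C2)ccc1O[Si](C)(C)C(C)(C)C | intermediate
9 | vanillin (4-hydroxy-3-methoxybenzaldehyde) | COc1cc(C=O)ccc1O | starting material
10 | 4-(tert-butyldimethylsilyloxy)-3-methoxybenzaldehyde | COc1cc(C=O)ccc1O[Si](C)(C)C(C)(C)C | intermediate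
11 | lithium enolate of 8 | COc1cc(C[C@H]2COC([O-])=C2)ccc1O[Si](C)(C)C(C)(C)C.[Li+] | intermediate (not isolated)
12 | chlorobis(cyclopentadienyl)zirconium enolate of 8 | COc1cc(C[C@H]2COC([O-])=C2)ccc1O[Si](C)(C)C(C)(C)C.[Cl-].[Zr+4].c1cc[cH-]c1.c1cc[cH-]c1 | intermediate (not isolated)
13 | (3S,4R)-3-[(S)-[4-(tert-butyldimethylsilyloxy)-3-methoxyphenyl](hydroxy)methyl]-4-[4-(tert-butyldimethylsilyloxy)-3-methoxybenzyl]dihydrofuran-2(3H)-one | COc1cc(C[C@H]2COC(=O)[C@@H]2[C@H](O)c2ccc(O[Si](C)(C)C(C)(C)C)c(OC)c2)ccc1O[Si](C)(C)C(C)(C)C | intermediate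
14 | (3S,4R)-3-[(S)-hydroxy(4-hydroxy-3-methoxyphenyl)methyl]-4-(4-hydroxy-3-methoxybenzyl)dihydrofuran-2(3H)-one | COc1cc(C[C@H]2COC(=O)[C@@H]2[C@H](O)c2ccc(O)c(OC)c2)ccc1O | target

**Totals**
Total step count: 6. Longest linear sequence: 5 steps (1 → 2 → 4 → 8 → 13 → 14).

**Steps most likely to fail**

Step 3 (NHC homoenolate/formaldehyde annulation). This step has no direct precedent. The risks are acyl-anion attack on formaldehyde instead of homoenolate attack, enal self-annulation, base-induced migration of the double bond toward the arene, and an unknown level and sense of enantioselectivity. The fallback sets out from 10 and comes back at 8. Wittig olefination of 10 with methyl 3-carboxy-2-(triphenylphosphoranylidene)propanoate gives the Stobbe-type half-ester (E)-4-[4-(tert-butyldimethylsilyloxy)-3-methoxyphenyl]-3-(methoxycarbonyl)but-3-enoic acid F1. Rh–Et-DuPHOS-catalysed asymmetric hydrogenation (the ligand enantiomer that delivers R) gives (R)-4-[4-(tert-butyldimethylsilyloxy)-3-methoxyphenyl]-3-(methoxycarbonyl)butanoic acid F2. Chemoselective reduction of the ester in its potassium carboxylate salt with Ca(BH4)2 in EtOH, followed by mild acidification, closes the lactone to 8.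

Step 5 (syn-selective aldol). Syn selectivity of zirconium enolates is established for ketone, amide and ester enolates but is an extrapolation for this lactone, so the C7′ ratio may be modest. The fallback sets out from 8 (with 10) and comes back at 13. A plain lithium-enolate aldol (LDA, THF, −78 °C) gives 13 mixed with its C7′ epimer (3S,4R)-3-[(R)-[4-(tert-butyldimethylsilyloxy)-3-methoxyphenyl](hydroxy)methyl]-4-[4-(tert-butyldimethylsilyloxy)-3-methoxybenzyl]dihydrofuran-2(3H)-one F3. Dess–Martin oxidation of the mixture converges both epimers on the keto lactone (3S,4R)-3-[4-(tert-butyldimethylsilyloxy)-3-methoxybenzoyl]-4-[4-(tert-butyldimethylsilyloxy)-3-methoxybenzyl]dihydrofuran-2(3H)-one F4. Chelation-controlled reduction with Zn(BH4)2 in Et2O at −20 °C delivers hydride anti to the ring substituent of the zinc chelate and gives the syn alcohol 13.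

Step 2 (cross-metathesis). The allylarene can isomerise to the propenylarene, and the product enal has acidic benzylic γ-hydrogens. The fallback sets out from 2 and comes back at 4. Lemieux–Johnson cleavage of 2 (cat. OsO4, NaIO4, 2,6-lutidine, dioxane–water) gives 2-[4-(tert-butyldimethylsilyloxy)-3-methoxyphenyl]acetaldehyde F5. Wittig two-carbon homologation of this aldehyde with (triphenylphosphoranylidene)acetaldehyde in toluene gives the E enal 4.

**Further compounds**
F1 | step 3 | (E)-4-[4-(tert-butyldimethylsilyloxy)-3-methoxyphenyl]-3-(methoxycarbonyl)but-3-enoic acid | COC(=O)/C(CC(=O)O)=C/c1ccc(O[Si](C)(C)C(C)(C)C)c(OC)c1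
F2 | step 3 | (R)-4-[4-(tert-butyldimethylsilyloxy)-3-methoxyphenyl]-3-(methoxycarbonyl)butanoic acid | COC(=O)[C@@H](CC(=O)O)Cc1ccc(O[Si](C)(C)C(C)(C)C)c(OC)c1
F3 | step 5 | (3S,4R)-3-[(R)-[4-(tert-butyldimethylsilyloxy)-3-methoxyphenyl](hydroxy)methyl]-4-[4-(tert-butyldimethylsilyloxy)-3-methoxybenzyl]dihydrofuran-2(3H)-one | COc1cc(C[C@H]2COC(=O)[C@@H]2[C@@H](O)c2ccc(O[Si](C)(C)C(C)(C)C)c(OC)c2)ccc1O[Si](C)(C)C(C)(C)C
F4 | step 5 | (3S,4R)-3-[4-(tert-butyldimethylsilyloxy)-3-methoxybenzoyl]-4-[4-(tert-butyldimethylsilyloxy)-3-methoxybenzyl]dihydrofuran-2(3H)-one | COc1cc(C[C@H]2COC(=O)[C@@H]2C(=O)c2ccc(O[Si](C)(C)C(C)(C)C)c(OC)c2)ccc1O[Si](C)(C)C(C)(C)C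
F5 | step 2 | 2-[4-(tert-butyldimethylsilyloxy)-3-methoxyphenyl]acetaldehyde | O=CCc1ccc(O[Si](C)(C)C(C)(C)C)c(OC)c1
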